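The numbers in the tables come from a simulation with constants of no real substance; noise was put on by code.

1. Follow the ratio c(isomer of the product)/c(target). The asked share of target, the selectivity, equals 1/(1 + ratio).

all flasks: starting material 0.079 M

| flask | coupling partner | remark | time |
|---|---|---|---|
| Wednesday's | 0.74 equiv | run made earlier |  |
| Sunday's | 1.7 equiv | run made earlier |  |
| flask | 1.10 equiv |  | 2.5 min |

| run | time / s | target / % | isomer of the product / % |
|---|---|---|---|
| Wednesday's | 10.0 | 4.6 | 0.6 |
| Wednesday's | 25.0 | 5.9 | 0 |
| Wednesday's | 40.0 | 5.8 | 0.3 |
| Wednesday's | 60.0 | 6.3 | 0.3 |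
| Wednesday's | 90.0 | 6.7 | 0.2 |
| Wednesday's | 120 | 6.7 | 0 |
| Sunday's | 20.0 | 12.8 | 0.3 |
| Sunday's | 40.0 | 12.3 | 0.9 |
| Sunday's | 60.0 | 13.1 | 0.6 |
| Sunday's | 80.0 | 13.4 | 0.7 |
| Sunday's | 90.0 | 13.4 | 0.7 |
| Sunday's | 120 | 14.0 | 1.3 |

(readings scatter by 0.3 percentage points)

* share of target in target plus isomer of the product at 0.80 s
* share of target in target plus isomer of the product at 10 s
* share of target in target plus isomer of the product at 2.5 min
* which of target and isomer of the product there is more of at 2.5 min



2. In Sunday's run, target moves from 12.8% at 20.0 s to 14.0% at 120 s. Isomer of the product moves from 0.3% to 1.3%. Target has slowed, but isomer of the product may still be creeping upward.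

3. Single isomer readings lie close to the scatter of 0.3 percentage points, so the last 3 readings of each run are pooled. This assumes that the charge of coupling partner cancels from the ratio. Summed isomer over summed target gives 0.0529, at a mean time of 93.3 s.

4. Assume that the ratio grows from near zero in proportion to time. The reading then gives 0.0340 /min, the drift: isomer of the product gained per unit of target, per unit time.

5. At 2.5 min in the new flask the drift gives a ratio of 0.0850, which is below one, so target leads. This reckoning puts the share at 92.2%. For 10 s it gives 99.4%.

6. For 0.80 s, 10 s and 2.5 min the forecast gives 99%, 98% and 95% (range of the last 91% to 98%), with target ahead. Its ground is that the isomer's rise “suggests slow later formation”. Its final share stands higher than this reckoning.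

7. At 0.80 s, 10 s and 2.5 min the flask gives 99.9%, 98.5% and 92.5%, so the forecast held. At 2.5 min it holds 9.43% of target against 0.761% of isomer of the product. The drift puts equal amounts at 29.4 min, about ten times the asked time. At 25.0 min this flask still holds 10.9% of target against 6.18% of isomer of the product.

    starting material ⇌ other conformer (K = 7.70, k = 0.00770 /s)
    starting material + coupling partner → target (k = 0.170 /M/s)
    coupling partner + other conformer → isomer of the product (k = 0.0790 /M/s)
    coupling partner ⇌ dormant form (K = 26.0, k = 0.110 /s)
    2 starting material → homo dimer (k = 0.340 /M/s)

8. A neighbour flask has 0.13 M of starting material, with the same equivalents and time. The drift was read at 0.079 M; carried over unchanged as an assumption, it gives 92.2% there at 2.5 min. The computed share in that neighbour flask is 93.2%.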